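## The problem

Piscisoflavone A (19) is an isoflavone: a 7-hydroxychromen-4-one (rings A and C) whose C3 carries a pentasubstituted ring B. Ring B has oxygen at C2′, C4′ and C5′, a prenyl group at C3′ between the two free phenols, and hydrogen only at C6′. There is no stereocentre and the one alkene ends in two methyl groups, so the task is regiocontrol and functional-group tolerance, not stereocontrol. Ring B needs four contiguous substituents placed without ambiguity, with O5′ methylated and O2′ and O4′ free at the end. The prenyl group is ortho to both ring B phenols; strong acid would cyclise it to a dimethylchroman, and hydrogenolysis, strong electrophiles and oxidants are excluded late in the route. A free 2′-OH in an open-chain precursor can attack C4 or C2 and close a furan instead of ring C, so O2′ must stay masked until the pyranone exists and must be distinguishable from O1. The feature that allows a convergent union is that C4 is a carbonyl carbon bonded only to C4a of ring A and to C3, and C3 is simply the benzylic carbon of ring B. Carbon monoxide can therefore become C4 and join an A-ring aryl electrophile to a B-ring benzyl nucleophile, leaving C2 as a single carbon to be inserted between C3 and the ring A oxygen that becomes O1.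

## Retrosynthesis

**19 ⇒ 18.** The O–CH2 bonds of the two MOM ethers at O2′ and O4′ are cut. MOM is preferred to benzyl (hydrogenolysis would reduce the prenyl group), to methyl (O5′ must remain the only methyl ether) and to silyl (unsafe beside an aryllithium). It is also the group that directs the lithiation used earlier. 18 differs from 19 only in these two acetals. The forward step needs acid mild enough that the prenyl group does not add to either neighbouring phenol.

**18 ⇒ 16 (through 17).** Ring C is opened at O1–C2 and C2–C3, removing C2 as a one-carbon unit at the formic acid oxidation level and leaving the 2-hydroxydeoxybenzoin 16. In the forward direction the enaminone 17 is passed through. The neighbouring cut at C3–C1′ would need a crowded ring B aryl metal and leaves no role for carbon monoxide; this cut keeps C3 as the benzylic carbon of ring B. 16 is open-chain with two separate aromatic halves. The forward reaction requires the 2-OH of ring A to be the only free oxygen within reach of C2 and C4, so O2′ and O4′ stay as MOM ethers.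

**16 ⇒ 15.** Two O–acetyl bonds on ring A are cut. Esters on ring A and acetals on ring B are what distinguish O1 from O2′, since mild base removes only the esters. Because both ring A oxygens carry the same group, no selective monoprotection of a resorcinol is needed anywhere. 15 has the same skeleton as 16 and is the direct product of the fragment union. The forward methanolysis must be faster than enolisation of the benzylic ketone.

**15 ⇒ 13 + 14 + 11.** Both bonds to the carbonyl carbon, C4a–C4 and C4–C3, are cut, giving the aryl iodide 13, carbon monoxide 14 and the benzylzinc chloride 11. Friedel–Crafts or Hoesch acylation would need strong acid, which neither the MOM ethers nor the prenyl group tolerate. A stepwise acylation would need a separately prepared ring A acid derivative. The three-component cut makes two skeletal bonds in one catalytic step from the simplest possible ring A partner. The forward reaction must favour CO insertion over direct aryl–benzyl coupling, and the organometallic must ignore aryl acetates and the product ketone.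

**11 ⇒ 10 ⇒ 8 (through 9).** The C–Zn and C–Cl bonds are traced back to the benzylic C–O bond of alcohol 8. The alcohol is the stable, purifiable storage form; the chloride 10 and the zinc reagent 11 are made immediately before use. The forward steps must avoid protic or Lewis acid.

**8 ⇒ 5 + 6.** The aryl–prenyl bond at C3′ is cut, giving the benzylic alcohol 5 and prenyl bromide 6. This position lies between the two MOM ethers, each of which has its other ortho position blocked, so directed lithiation has one clearly preferred site. Electrophilic prenylation of a free resorcinol would give O- and C-alkylation mixtures, and a Claisen route would take three steps. Introducing the prenyl group after the benzylic carbon means no electrophilic reagent and no second lithiation is applied to a prenylated ring.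

**5 ⇒ 4 ⇒ 3 ⇒ 1 (through 2).** The benzylic C–H (reduction), the two MOM O–CH2 bonds and finally the ring–CHO bond are cut, leading to 4-methoxyresorcinol 1. Formylation of 1 has one strongly preferred site, para to one hydroxyl and ortho to the other; it passes through the iminium salt 2. 1 already holds the three ring B oxygens, with the correct one methylated.

**13 ⇒ 12.** The two O–acetyl bonds are cut, giving 4-iodoresorcinol 12. No selectivity is required, and the iodine already sits at the future C4a, ortho to the future O1 and para to O7.

## Roads not taken

**Alternative 1:** The cut goes through ring B: C5′–C6′, C1′–C2′ and C2′–C3′.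
- **Cut and key step.** C1′ and C6′ come from the alkyne of 3-ethynyl-7-(methoxymethoxy)chromen-4-one (A2). C5′, C4′ and C3′ come from pentacarbonyl{methoxy[1-(methoxymethoxy)ethenyl]methylidene}chromium, (CO)5Cr=C(OMe)C(OMOM)=CH2 (A3). C2′ comes from one CO ligand. A Dötz benzannulation would give the 4-methoxyphenol A1, with ring B already on C3 of a finished chromone.
- **Merits.** The chromone is complete before O2′ exists, so the furan-closure problem of an open-chain 2′-hydroxy ketone never arises. The para relation of 2′-OH and 5′-OMe and the position of O4′ follow from the mechanism. The larger alkyne substituent ends up next to the phenol, which is the regiochemistry needed.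
- **Weak points.** A1 has no prenyl group. C3′ would have to be alkylated afterwards between a phenol and a MOM ether, realistically by O-allylation and Claisen rearrangement, on a ring that is an easily oxidised hydroquinone monoether. A2 is an electron-poor, conjugate-acceptor alkyne, the class least suited to benzannulation. A3 is an electron-rich, little-used carbene complex. Chromium is stoichiometric and must be removed oxidatively.
- **Comparison.** This road is better in avoiding the O1/O2′ competition altogether. The chosen plan offers instead a catalytic union at 25–40 °C, a prenyl group placed early where lithiation is unambiguous, and no late C-alkylation of ring B.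

**Alternative 2:** Ring C is cut at C3–C4 and O1–C2.
- **Cut and key step.** 2-Hydroxy-4-(methoxymethoxy)benzaldehyde (A5) supplies ring A, O1 and C4. The aryl(silyl)alkyne A6 supplies C2, C3 and ring B. With [RhCl(cod)]2, C5H2Ph4 and Cu(OAc)2, phenoxide-directed acyl C–H rhodation, alkyne insertion and C–O reductive elimination would give the 2-silylchromone A4. Protodesilylation and MOM removal would finish the synthesis.
- **Merits.** Ring C forms in one step with no deoxybenzoin, no one-carbon insertion and no ester cleavage, so after fragment union this road is two steps shorter than the chosen one. A5 is made in one step with reliable selectivity because its 2-OH is hydrogen-bonded. The silyl group could probably be lost in the final acid step.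
- **Weak points.** The regiochemistry depends on the silyl group steering the insertion. That is plausible for simple aryl(silyl)alkynes but less certain for an electron-rich aryl group whose ortho MOM oxygen can bind rhodium. The reaction needs temperatures well above 100 °C with a stoichiometric divalent copper oxidant, under which the prenyl alkene can coordinate, migrate or be oxidised at its allylic positions. Decarbonylation of the aroylrhodium intermediate is a known side path. A6 still needs a prenylated ring B precursor, so it is no shorter than 11.
- **Comparison.** This alternative is superior in step count after the union and in the economy of ring C formation. The chosen plan offers a union whose regiochemistry cannot go wrong, because CO can only bridge the two carbons offered to it, and conditions that do not endanger the prenyl group.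

**Alternative 3:** The cut is C1′–C2′ of ring B, traced back to a squaric acid derivative.
- **Cut and key step.** The racemic cyclobutenone A8 carries C2′ as its carbonyl, the prenyl group on the future C3′, an isopropoxy group on the future C4′, a methoxy group on the sp3 carbon that becomes C5′, and a 2-(chromon-3-yl)ethenyl group that supplies C6′ and C1′. On heating, 4π ring opening to a dienylketene, 6π electrocyclisation and tautomerisation (Moore rearrangement) would give phenol A7.
- **Merits.** All four contiguous substituents of ring B come from the four-membered ring with full positional control and without aromatic substitution or lithiation. The three ring B oxygens emerge differentiated as free OH, isopropyl ether and methyl ether. The prenyl group is in place before the ring exists.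
- **Weak points.** A8 requires addition of a chromone-bearing vinyl nucleophile to a squarate-derived dione, and a chromone is itself electrophilic at C2 and C4, so the chromone would have to be masked or built later. The isopropyl ether must finally be cleaved by a strong Lewis acid next to an ortho-prenyl group and a methyl ether, which is harder than MOM removal. Both partners need several steps, so the route is longer.
- **Comparison.** This road is better in the unambiguous construction of the crowded ring B. The chosen plan answers with a short functionalisation of a commercial resorcinol, each position decided by a well-precedented directing effect, and a union of stable fragments.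

Key step: step 8

Assumption: 11 is drawn as the monomeric benzylzinc chloride (in THF it is the LiCl adduct), and 17 as its E isomer, although the geometry of this push–pull alkene does not affect ring closure.

## Route

**Step 1**
Reactants: 1 4-methoxyresorcinol (4-methoxybenzene-1,3-diol)
Product: 3 2,4-dihydroxy-5-methoxybenzaldehyde, via aryl iminium chloride 2 (not isolated)
Conditions: POCl3, DMF, MeCN, −15 → 25 °C; then H2O, 50 °C
Reagents that add atoms: N,N-dimethylformamide, CN(C)C=O; water, O
Why: Vilsmeier–Haack formylation; the chloroiminium ion attacks the one ring position that is para to one hydroxyl, ortho to the other and not flanked by two substituents, and hydrolysis of iminium salt 2 gives the aldehyde.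

**Step 2**
Reactants: 3 2,4-dihydroxy-5-methoxybenzaldehyde
Product: 4 5-methoxy-2,4-bis(methoxymethoxy)benzaldehyde
Conditions: MOMCl (3 equiv), i-Pr2NEt (4 equiv), CH2Cl2, 0 → 40 °C
Reagents that add atoms: chloromethyl methyl ether, COCCl
Why: Williamson-type O-alkylation of both phenols; excess reagent and gentle warming are needed to alkylate the hydrogen-bonded 2-OH as well as the 4-OH.

**Step 3**
Reactants: 4 5-methoxy-2,4-bis(methoxymethoxy)benzaldehyde
Product: 5 [5-methoxy-2,4-bis(methoxymethoxy)phenyl]methanol
Conditions: NaBH4, MeOH, 0 °C
Reagents that add atoms: none
Why: Hydride reduction of an aryl aldehyde to the benzylic alcohol; MOM ethers and the methyl ether are inert.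

**Step 4**
Reactants: 5 [5-methoxy-2,4-bis(methoxymethoxy)phenyl]methanol; 6 prenyl bromide (1-bromo-3-methylbut-2-ene)
Product: 8 [5-methoxy-2,4-bis(methoxymethoxy)-3-(3-methylbut-2-enyl)phenyl]methanol, via dilithiated benzyl alkoxide 7 (not isolated)
Conditions: n-BuLi (2.3 equiv), THF, −20 → 0 °C; CuBr·SMe2 (10 mol %), 6 (1.2 equiv), −40 → 0 °C; then H2O
Reagents that add atoms: none
Why: Directed ortho-metalation: after deprotonation of the alcohol, n-BuLi lithiates the carbon between the two MOM ethers, each of which must point toward it because its other neighbour is substituted; the aryllithium is then alkylated at the primary carbon of 6 much faster than the lithium alkoxide is.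

**Step 5**
Reactants: 8 [5-methoxy-2,4-bis(methoxymethoxy)-3-(3-methylbut-2-enyl)phenyl]methanol
Product: 10 1-(chloromethyl)-5-methoxy-2,4-bis(methoxymethoxy)-3-(3-methylbut-2-enyl)benzene, via benzylic mesylate 9 (not isolated)
Conditions: MsCl, Et3N, LiCl, THF, 0 → 25 °C; used without chromatography
Reagents that add atoms: lithium chloride, [Li+].[Cl-]; methanesulfonyl chloride, CS(=O)(=O)Cl (activates the alcohol, its atoms remain only in 9, its chloride can also end up in 10)
Why: Mesylation followed by in situ displacement by chloride; the electron-rich benzylic mesylate is substituted readily, and the basic, non-acidic medium spares the MOM ethers and the prenyl alkene.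

**Step 6**
Reactants: 10 1-(chloromethyl)-5-methoxy-2,4-bis(methoxymethoxy)-3-(3-methylbut-2-enyl)benzene
Product: 11 [5-methoxy-2,4-bis(methoxymethoxy)-3-(3-methylbut-2-enyl)benzyl]zinc chloride (THF solution, titrated and used directly)
Conditions: Zn dust, LiCl, THF, 0 → 25 °C, slow addition of 10
Reagents that add atoms: zinc, [Zn]
Why: LiCl-promoted oxidative insertion of zinc into a benzylic C–Cl bond, a standard entry to benzylzinc chlorides; ethers and the alkene are tolerated, and low temperature with slow addition limits Wurtz-type homocoupling.

**Step 7**
Reactants: 12 4-iodoresorcinol (4-iodobenzene-1,3-diol)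
Product: 13 4-iodo-1,3-phenylene diacetate
Conditions: Ac2O, pyridine, DMAP (cat.), CH2Cl2, 0 → 25 °C
Reagents that add atoms: acetic anhydride, CC(=O)OC(C)=O
Why: DMAP-catalysed O-acylation of both phenols; no regioselectivity is needed, and the esters mark the ring A oxygens as the ones to be freed before ring closure.

**Step 8**
Reactants: 13 4-iodo-1,3-phenylene diacetate; 14 carbon monoxide; 11 [5-methoxy-2,4-bis(methoxymethoxy)-3-(3-methylbut-2-enyl)benzyl]zinc chloride
Product: 15 4-{2-[5-methoxy-2,4-bis(methoxymethoxy)-3-(3-methylbut-2-enyl)phenyl]acetyl}-1,3-phenylene diacetate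
Conditions: Pd(PPh3)4 (5 mol %), CO (1 atm), THF, 25 → 40 °C, slow addition of 11 (1.5 equiv)
Reagents that add atoms: none
Why: Carbonylative Negishi cross-coupling, a known route from aryl iodides, CO and benzyl- or alkylzinc halides to unsymmetrical ketones. Zerovalent palladium inserts into the C–I bond of 13, CO coordinates and migrates to give an aroyl complex of divalent palladium, the benzyl group is transferred from zinc, and reductive elimination releases the ketone and regenerates zerovalent palladium. C4a–C4 and C4–C3 are thus both formed in one catalytic cycle. No ring is closed and no stereocentre is created. The selectivity required is carbonylative over direct aryl–benzyl coupling; it is secured by the CO atmosphere, by the ortho-acetoxy group, which hinders transmetalation at the crowded arylpalladium stage more than it hinders CO insertion, and by slow addition of 11 so that its concentration stays low. Chemoselectivity rests on the low nucleophilicity and basicity of the benzylzinc chloride, which should not attack aryl acetates, MOM ethers, the prenyl alkene or the product ketone at these temperatures. Because ring A carries esters and ring B acetals, the product is already set up for unmasking only O1 and O7.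

**Step 9**
Reactants: 15 4-{2-[5-methoxy-2,4-bis(methoxymethoxy)-3-(3-methylbut-2-enyl)phenyl]acetyl}-1,3-phenylene diacetate
Product: 16 1-(2,4-dihydroxyphenyl)-2-[5-methoxy-2,4-bis(methoxymethoxy)-3-(3-methylbut-2-enyl)phenyl]ethan-1-one
Conditions: K2CO3 (0.3 equiv), MeOH–THF, 0 → 25 °C
Reagents that add atoms: none
Why: Base-catalysed methanolysis (transesterification) of aryl acetates; intermolecular attack of methoxide at 0 °C is much faster than enolisation of the benzylic ketone, which would otherwise open a Baker–Venkataraman-type acyl shift, and MOM ethers are stable to base.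

**Step 10**
Reactants: 16 1-(2,4-dihydroxyphenyl)-2-[5-methoxy-2,4-bis(methoxymethoxy)-3-(3-methylbut-2-enyl)phenyl]ethan-1-one
Product: 18 7-hydroxy-3-[5-methoxy-2,4-bis(methoxymethoxy)-3-(3-methylbut-2-enyl)phenyl]-4H-chromen-4-one, via enaminone 17 (not isolated)
Conditions: Me2NCH(OMe)2 (1.5–2 equiv), THF, 65 °C
Reagents that add atoms: N,N-dimethylformamide dimethyl acetal, COC(OC)N(C)C
Why: Standard isoflavone synthesis from a 2-hydroxydeoxybenzoin: the formamide acetal condenses at the doubly activated methylene to give enaminone 17, and the ring A 2-OH then adds to the enamine carbon (6-endo-trig) with loss of dimethylamine; ring B oxygens are MOM-blocked so only O1 can close, and a small excess of reagent at moderate temperature limits methylation of the 7-OH.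

**Step 11**
Reactants: 18 7-hydroxy-3-[5-methoxy-2,4-bis(methoxymethoxy)-3-(3-methylbut-2-enyl)phenyl]-4H-chromen-4-one
Product: 19 piscisoflavone A, 3-[2,4-dihydroxy-5-methoxy-3-(3-methylbut-2-enyl)phenyl]-7-hydroxy-4H-chromen-4-one
Conditions: 3 M aq. HCl, MeOH, 40 °C, stopped as soon as 18 is consumed
Reagents that add atoms: none
Why: Acid-catalysed acetal exchange of aryl MOM ethers with methanol; dilute acid at or below 40 °C is chosen because ortho-prenyl phenols cyclise to chromans under stronger acid, while the chromone and the methyl ether are inert.

## Compound list

1 | 4-methoxyresorcinol (4-methoxybenzene-1,3-diol) | COc1ccc(O)cc1O | starting material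
2 | N-[(2,4-dihydroxy-5-methoxyphenyl)methylidene]-N-methylmethanaminium chloride | COc1cc(C=[N+](C)C)c(O)cc1O.[Cl-] | intermediate (not isolated)
3 | 2,4-dihydroxy-5-methoxybenzaldehyde | COc1cc(C=O)c(O)cc1O | intermediate
4 | 5-methoxy-2,4-bis(methoxymethoxy)benzaldehyde | COc1cc(C=O)c(OCOC)cc1OCOC | intermediate
5 | [5-methoxy-2,4-bis(methoxymethoxy)phenyl]methanol | COc1cc(CO)c(OCOC)cc1OCOC | intermediate
6 | prenyl bromide (1-bromo-3-methylbut-2-ene) | CC(C)=CCBr | starting material
7 | lithium [3-lithio-5-methoxy-2,4-bis(methoxymethoxy)phenyl]methanolate | COc1cc(CO[Li])c(OCOC)c([Li])c1OCOC | intermediate (not isolated)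
8 | [5-methoxy-2,4-bis(methoxymethoxy)-3-(3-methylbut-2-enyl)phenyl]methanol | COc1cc(CO)c(OCOC)c(CC=C(C)C)c1OCOC | intermediate
9 | 5-methoxy-2,4-bis(methoxymethoxy)-3-(3-methylbut-2-enyl)benzyl methanesulfonate | COc1cc(COS(C)(=O)=O)c(OCOC)c(CC=C(C)C)c1OCOC | intermediate (not isolated)
10 | 1-(chloromethyl)-5-methoxy-2,4-bis(methoxymethoxy)-3-(3-methylbut-2-enyl)benzene | COc1cc(CCl)c(OCOC)c(CC=C(C)C)c1OCOC | intermediate
11 | [5-methoxy-2,4-bis(methoxymethoxy)-3-(3-methylbut-2-enyl)benzyl]zinc chloride | COc1cc(C[Zn]Cl)c(OCOC)c(CC=C(C)C)c1OCOC | intermediate
12 | 4-iodoresorcinol (4-iodobenzene-1,3-diol) | Oc1ccc(I)c(O)c1 | starting material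
13 | 4-iodo-1,3-phenylene diacetate | CC(=O)Oc1ccc(I)c(OC(C)=O)c1 | intermediate
14 | carbon monoxide | [C-]#[O+] | starting material
15 | 4-{2-[5-methoxy-2,4-bis(methoxymethoxy)-3-(3-methylbut-2-enyl)phenyl]acetyl}-1,3-phenylene diacetate | CC(=O)Oc1ccc(C(=O)Cc2cc(OC)c(OCOC)c(CC=C(C)C)c2OCOC)c(OC(C)=O)c1 | intermediate
16 | 1-(2,4-dihydroxyphenyl)-2-[5-methoxy-2,4-bis(methoxymethoxy)-3-(3-methylbut-2-enyl)phenyl]ethan-1-one | COc1cc(CC(=O)c2ccc(O)cc2O)c(OCOC)c(CC=C(C)C)c1OCOC | intermediate
17 | (E)-1-(2,4-dihydroxyphenyl)-3-(dimethylamino)-2-[5-methoxy-2,4-bis(methoxymethoxy)-3-(3-methylbut-2-enyl)phenyl]prop-2-en-1-one | CN(C)/C=C(/C(=O)c1ccc(O)cc1O)c1cc(OC)c(OCOC)c(CC=C(C)C)c1OCOC | intermediate (not isolated)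
18 | 7-hydroxy-3-[5-methoxy-2,4-bis(methoxymethoxy)-3-(3-methylbut-2-enyl)phenyl]-4H-chromen-4-one | COc1cc(-c2coc3cc(O)ccc3c2=O)c(OCOC)c(CC=C(C)C)c1OCOC | intermediate
19 | piscisoflavone A, 3-[2,4-dihydroxy-5-methoxy-3-(3-methylbut-2-enyl)phenyl]-7-hydroxy-4H-chromen-4-one | COc1cc(-c2coc3cc(O)ccc3c2=O)c(O)c(CC=C(C)C)c1O | target

## Step count and least certain steps

Total: 11 steps. Longest linear sequence: 10 steps (steps 1–6, then 8–11); step 7 is the one-step side branch to 13.

**Step 8 (key step).** The most likely failure is direct, non-carbonylative coupling or incomplete CO uptake. The arylpalladium species from the diacetate is less electron-rich than the aryl ethers for which CO insertion is fastest, and benzyl transfer from zinc is quick. Homocoupling of the zinc reagent under CO is a second drain. Fallback: the carbonyl carbon is brought in with ring A instead of as a gas. 2,4-Dihydroxybenzoic acid F1 (purchased) is acetylated with Ac2O and pyridine to 2,4-diacetoxybenzoic acid F2. Oxalyl chloride with catalytic DMF converts F2 into 2,4-diacetoxybenzoyl chloride F3. Pd(PPh3)4-catalysed acylation of 11 with F3 in THF (Negishi acylation) gives 15. This fallback sets out from 11 and rejoins the route at 15.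

**Step 4.** The most likely failures are competing lithiation at the ring position between the alkoxymethyl and methoxy groups, O-prenylation of the lithium alkoxide, or sluggish reaction of a poorly soluble dianion. Fallback: the alcohol is silylated first. 5 is treated with TBSCl and imidazole to give tert-butyl{[5-methoxy-2,4-bis(methoxymethoxy)benzyl]oxy}dimethylsilane F4. n-BuLi lithiates F4 between the MOM ethers to the aryllithium F5, which is alkylated with 6 to the prenylated silyl ether F6. Bu4NF in THF then gives 8. This fallback sets out from 5 and rejoins at 8.

**Step 6.** The most likely failures are Wurtz-type homocoupling during insertion, or ionisation of the very electron-rich benzylic chloride (assisted by the ortho and para oxygens, with capture by the neighbouring acetal oxygen) before zinc inserts. Fallback: the polarity of the union is reversed so that no benzyl metal is needed. 13 is borylated (B2pin2, KOAc, PdCl2(dppf), dioxane, 80 °C) to 4-(4,4,5,5-tetramethyl-1,3,2-dioxaborolan-2-yl)-1,3-phenylene diacetate F7. Carbonylative Suzuki coupling of 10 with F7 under CO (Pd(OAc)2 with a phosphine, anhydrous K3PO4, toluene) gives 15 by oxidative addition of the benzylic chloride, CO insertion and aryl transfer from boron. Partial loss of acetate under the base would matter little, since step 9 removes both esters. This fallback sets out from 10 and 13 and rejoins at 15.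

**Step 10.** The most likely failure is O-methylation of the acidic 7-OH by the formamide acetal, or enaminone formation without clean ring closure. Fallback: the 7-oxygen is protected before ring closure. The 4-OH of 16, the one not hydrogen-bonded to the ketone, is alkylated selectively with MOMCl and K2CO3 in acetone to give 1-[2-hydroxy-4-(methoxymethoxy)phenyl]-2-[5-methoxy-2,4-bis(methoxymethoxy)-3-(3-methylbut-2-enyl)phenyl]ethan-1-one F8. Condensation with N,N-dimethylformamide dimethyl acetal gives, through enaminone F9, 3-[5-methoxy-2,4-bis(methoxymethoxy)-3-(3-methylbut-2-enyl)phenyl]-7-(methoxymethoxy)-4H-chromen-4-one F10. The acid treatment of step 11 then removes all three MOM groups to give 19. This fallback sets out from 16 and rejoins at 19.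

**Step 11.** The most likely failure is acid-catalysed cyclisation of the prenyl group onto the freed 2′- or 4′-OH, or addition of HCl or methanol across the alkene, because both new phenols are ortho to the prenyl group. Fallback: non-protic acetal cleavage through silyl ethers. TMSOTf with 2,2′-bipyridyl in CH2Cl2 at 0 °C converts the aryl MOM ethers of 18, and its free 7-OH, into trimethylsilyl ethers. This gives 3-[5-methoxy-3-(3-methylbut-2-enyl)-2,4-bis(trimethylsilyloxy)phenyl]-7-(trimethylsilyloxy)-4H-chromen-4-one F11, which water hydrolyses at neutral pH to 19. This fallback sets out from 18 and rejoins at 19.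

## Further compounds

F1 | step 8 | 2,4-dihydroxybenzoic acid (purchased) | O=C(O)c1ccc(O)cc1O
F2 | step 8 | 2,4-diacetoxybenzoic acid | CC(=O)Oc1ccc(C(=O)O)c(OC(C)=O)c1
F3 | step 8 | 2,4-diacetoxybenzoyl chloride | CC(=O)Oc1ccc(C(=O)Cl)c(OC(C)=O)c1
F4 | step 4 | tert-butyl{[5-methoxy-2,4-bis(methoxymethoxy)benzyl]oxy}dimethylsilane | COc1cc(CO[Si](C)(C)C(C)(C)C)c(OCOC)cc1OCOC
F5 | step 4 | {3-[(tert-butyldimethylsilyloxy)methyl]-5-methoxy-2,6-bis(methoxymethoxy)phenyl}lithium | COc1cc(CO[Si](C)(C)C(C)(C)C)c(OCOC)c([Li])c1OCOC
F6 | step 4 | tert-butyl{[5-methoxy-2,4-bis(methoxymethoxy)-3-(3-methylbut-2-enyl)benzyl]oxy}dimethylsilane | COc1cc(CO[Si](C)(C)C(C)(C)C)c(OCOC)c(CC=C(C)C)c1OCOC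
F7 | step 6 | 4-(4,4,5,5-tetramethyl-1,3,2-dioxaborolan-2-yl)-1,3-phenylene diacetate | CC(=O)Oc1ccc(B2OC(C)(C)C(C)(C)O2)c(OC(C)=O)c1
F8 | step 10 | 1-[2-hydroxy-4-(methoxymethoxy)phenyl]-2-[5-methoxy-2,4-bis(methoxymethoxy)-3-(3-methylbut-2-enyl)phenyl]ethan-1-one | COCOc1ccc(C(=O)Cc2cc(OC)c(OCOC)c(CC=C(C)C)c2OCOC)c(O)c1
F9 | step 10 | (E)-3-(dimethylamino)-1-[2-hydroxy-4-(methoxymethoxy)phenyl]-2-[5-methoxy-2,4-bis(methoxymethoxy)-3-(3-methylbut-2-enyl)phenyl]prop-2-en-1-one | CN(C)/C=C(/C(=O)c1ccc(OCOC)cc1O)c1cc(OC)c(OCOC)c(CC=C(C)C)c1OCOC
F10 | step 10 | 3-[5-methoxy-2,4-bis(methoxymethoxy)-3-(3-methylbut-2-enyl)phenyl]-7-(methoxymethoxy)-4H-chromen-4-one | COCOc1ccc2c(c1)occ(-c1cc(OC)c(OCOC)c(CC=C(C)C)c1OCOC)c2=O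
F11 | step 11 | 3-[5-methoxy-3-(3-methylbut-2-enyl)-2,4-bis(trimethylsilyloxy)phenyl]-7-(trimethylsilyloxy)-4H-chromen-4-one | COc1cc(-c2coc3cc(O[Si](C)(C)C)ccc3c2=O)c(O[Si](C)(C)C)c(CC=C(C)C)c1O[Si](C)(C)C
A1 | alternative 1 | 3-[2-hydroxy-5-methoxy-4-(methoxymethoxy)phenyl]-7-(methoxymethoxy)-4H-chromen-4-one | COCOc1ccc2c(c1)occ(-c1cc(OC)c(OCOC)cc1O)c2=O
A2 | alternative 1 | 3-ethynyl-7-(methoxymethoxy)-4H-chromen-4-one | COCOc1ccc2c(c1)occ(C#C)c2=O
A3 | alternative 1 | pentacarbonyl{methoxy[1-(methoxymethoxy)ethenyl]methylidene}chromium | COC(C(=C)OCOC)=[Cr](=C=O)(=C=O)(=C=O)(=C=O)=C=O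
A4 | alternative 2 | 3-[5-methoxy-2,4-bis(methoxymethoxy)-3-(3-methylbut-2-enyl)phenyl]-7-(methoxymethoxy)-2-(trimethylsilyl)-4H-chromen-4-one | COCOc1ccc2c(c1)oc([Si](C)(C)C)c(-c1cc(OC)c(OCOC)c(CC=C(C)C)c1OCOC)c2=O
A5 | alternative 2 | 2-hydroxy-4-(methoxymethoxy)benzaldehyde | COCOc1ccc(C=O)c(O)c1
A6 | alternative 2 | {[5-methoxy-2,4-bis(methoxymethoxy)-3-(3-methylbut-2-enyl)phenyl]ethynyl}trimethylsilane | COc1cc(C#C[Si](C)(C)C)c(OCOC)c(CC=C(C)C)c1OCOC
A7 | alternative 3 | 3-[2-hydroxy-5-methoxy-3-(3-methylbut-2-enyl)-4-(propan-2-yloxy)phenyl]-7-(methoxymethoxy)-4H-chromen-4-one | COCOc1ccc2c(c1)occ(-c1cc(OC)c(OC(C)C)c(CC=C(C)C)c1O)c2=O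
A8 | alternative 3 | racemic 4-methoxy-4-{(E)-2-[7-(methoxymethoxy)-4-oxo-4H-chromen-3-yl]ethenyl}-2-(3-methylbut-2-enyl)-3-(propan-2-yloxy)cyclobut-2-en-1-one | COCOc1ccc2c(c1)occ(/C=C/C1(OC)C(OC(C)C)=C(CC=C(C)C)C1=O)c2=O
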